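(Readings and results were computed for substances that don't exist, noise included.)

**One number.** I decided to take the flask's late ratio of D to E from the spring run and to leave its early ratio open.

- spring: Z 0.45 M; J 0.30 mM; run made earlier
- flask: Z 0.30 M; J 0.30 mM; time 25 h

- spring (time / h: D / %, E / %): 0.667: 15.6, 19.7; 2.00: 14.5, 16.8; 3.00: 14.8, 17.1; 5.00: 14.2, 17.2

(scatter of a reading: 0.3 percentage points)

- ratio of D to E at 15 s
- ratio of D to E at 25 h

- what may be going on: Z <-> D; J + D -> J + Q; E <-> Z; D + J <-> E + J; Z + J -> L

**Balance ratio.** The last spring reading gave a ratio of D to E of 0.826. I put that first answer back against the readings at 2.00 h and 3.00 h, which gave 0.863 and 0.865. With 0.3 percentage points on each reading I took that spread as scatter and pooled them. The balance ratio, summed D over summed E across the flat stretch, came to 0.851. I read it as thermodynamic, not kinetic, control.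

**Z charge.** The flask takes less Z than the spring run, 0.30 M against 0.45 M. Z <-> D, E <-> Z and D + J <-> E + J have equal molecule counts on each side, so by hand c_Z cancels from the balance ratio.

**J charge.** J is charged at 0.30 mM in both, so the spring run offers no comparison on it. By hand, J moves D to Q and is lost to L, and I expected c_D and c_E to fall together.

**Time.** The asked 25 h is later than the last reading at 5.00 h, so I committed to 0.851 there. The asked 15 s is earlier than the first reading at 0.667 h, so the balance ratio gave me nothing for it.

**Forecast.** The forecast gave 0.65 at 15 s and 0.85 at 25 h, its early figure, in its words, “poorly constrained”.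

**The flask.** The flask gave 9.03 at 15 s and 0.862 at 25 h. In this flask D and E stood level at 0.0992 h.

    Z ⇌ D (K = 0.924, k = 1.79 min⁻¹)
    J + D → J + Q (k = 530 M⁻¹ min⁻¹)
    E ⇌ Z (k = 0.132 min⁻¹)
    D + J ⇌ E + J, rate k4*[J]*[D] forward; the back reaction follows from the equilibrium constant (K = 1.16, k = 223 M⁻¹ min⁻¹)
    Z + J → L (k = 0.570 M⁻¹ min⁻¹)

**Second flask.** This flask ended with Q at 80.8% and a ratio of 0.862, against the balance ratio of 0.851. The neighbour charged with 7.5 × 10⁻⁵ M of J ended with Q at 20.6%, and its ratio stood at 0.862.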